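## Analysis of the target

The target (23) is numbered here C1–C12: C1 is the quaternary carbon bearing CH3 and the oxymethyl carbon C12; C2, C3, C8 and C7 form the cyclobutane; C4 is the ketone; C5=C6 is the alkene with the methyl on C6; C8 is the methyl-bearing quaternary ring carbon; C9 and C10 are methylenes; C11 is the secondary carbinol carbon. The cyclobutane is shared by two bridged systems. C3 and C7 are spanned by C4(=O)–C5=C6(CH3), giving a verbenone-like bicyclo[3.1.1]hept-3-en-2-one. C2 and C8 are spanned on the opposite face by C1–C11–C10–C9, giving a bicyclo[4.1.1]octane. Of the six stereocentres, C2, C3, C7 and C8 are locked to one another by the two bridges. Only C1 and C11 carry independent information: O11 is cis to the C1 methyl and trans to C12 on the seven-membered ring, and C12 lies on the side of C7. The sensitive groups are the two angelate, (Z)-2-methylbut-2-enoate, esters, which isomerise to tiglates under nucleophilic or basic catalysis, the enone, and the strained cage, which would open by retro-aldol cleavage if C2 carried oxygen while C4 is a ketone. The difficulty is a fully substituted, doubly bridged cyclobutane flanked by two all-carbon quaternary centres (C1 and C8). The strategy rests on the 1,4-relationship of C2 and C7 through C3 and C8. If C2 is the carbonyl carbon of a cycloheptanone and C7 the allylic methylene of a cis-fused cyclohexene, the C2–C7 bond is the bond that gamma-hydrogen abstraction and biradical collapse (Norrish–Yang) produce.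

## Retrosynthetic reasoning

**Ester C–O bonds.** The two angelates of 23 are cut last, to diol 20 and angelic acid 21. Acylating at the end spares the Z-alkenes every earlier base, nucleophile, radical and photon. The forward step must acylate a neopentyl primary and a hindered secondary alcohol without Z to E isomerisation.

**C4 carbonyl.** Enone 20 is traced to allylic alcohol 19, and 19 by desilylation to 18. The ketone is introduced only after C2 has lost its oxygen, because a C2 hydroxyl beta to a C4 ketone would open the cyclobutane by retro-aldol cleavage. The forward step must oxidise the allylic alcohol in the presence of two saturated alcohols.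

**C2–H bond.** 18 comes from tertiary cyclobutanol 16 through its methyl oxalate 17 by radical deoxygenation. An oxalate is chosen because it is installed without strong base; the alkoxide of 16 is a 2-vinylcyclobutoxide and would fragment. Ionic removal of the hydroxyl is excluded because a cyclobutyl cation would rearrange. The radical at C2 has three ring bonds, so hydrogen can only arrive where oxygen was.

**C2–C7 bond (key disconnection).** Cutting C2–C7 in 16 gives the cis-fused cycloheptanone 15, in which C2 is a ketone and C7 an allylic CH2 in the gamma position. This one cut removes the cyclobutane and both bridged ring systems and leaves a plain fused 6/7 bicycle. The forward reaction must abstract H from C7, close at C7, and avoid cleavage.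

**C3–C4 and C7–C8 bonds.** 15 is a Diels–Alder adduct of enone 12 and silyl dienol ether 14. The cycloaddition sets the cis ring fusion and the C8 quaternary centre, and places a masked C4 oxygen. The diene must add to the enone face anti to the C1 methyl, with its CH2 terminus on C8 and with endo orientation. A trans-fused cyclic silylene across O11 and O12 holds the C1 methyl pseudoaxial on one face to direct this.

**Dienophile 12.** 12 is traced through diol 11 (silylene formation) and triol 10 (allylic oxidation) to ester 9 (reduction). The C3=C8 alkene of 9 is cut by ring-closing metathesis to diene 8. The ring is closed from an acyclic precursor because acyclic aldol chemistry fixes the C1/C11 relationship by a predictable rule.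

**C1–C2 bond.** 8 is cut between the quaternary carbon and the vinyl carbinol carbon, giving hydroxy ester 5 and acrolein 6 (Fráter–Seebach aldol). In the chelated dianion the electrophile enters anti to the alkoxide. This places the future C2 anti and the methyl syn to O11 in the extended chain, which is O11 cis to CH3 in the ring. The new carbinol centre is later oxidised, so its configuration is irrelevant.

**C11 stereocentre and chain.** 5 comes from β-keto ester 4 by asymmetric hydrogenation, and 4 from 1 and 2 by dianion alkylation.

**Diene.** 14 comes from 3-methylbut-2-enal 13 by gamma-enolisation and O-silylation.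

## Alternatives that were turned down

**Alternative 1:** The C1–C11 bond is cut, so the seven-membered ring is closed last onto a finished bicyclo[3.1.1]heptenone. Forward, SmI2 would convert an α-bromo ester group on the carbon attached to C2 into a samarium enolate that adds to an aldehyde group at the end of the three-carbon arm on C8, giving hydroxy ester A1 with C1 and C11 formed together.
- For: Reformatsky-type aldol closures with divalent samarium tolerate medium rings, make the quaternary centre and the carbinol in one chelated step, and have none of the selectivity problems of a photoreaction. On the reliability of the ring-closing event this plan is stronger.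
- Against: the fully substituted cyclobutane with two cis-1,3 arms and the enone must already exist, so the hardest part is moved into the precursor. The enone is itself reduced by SmI2 and would need masking. The sense of the two new centres depends on a transition state spanning a rigid cage. The ester must later be reduced beside a ketone.
- Comparison: the chosen route gives up the safe closure, but sets C1 and C11 by acyclic reactions with firm rules and builds the cyclobutane and both bridged systems in one step from a Diels–Alder adduct.

**Alternative 2:** Two bonds are cut, C1–C2 and C8–C9, removing the four-carbon bridge at once. Forward, a Lewis acid activates an ester-bearing bicyclobutane unit; the fully substituted enol-ether carbon of a siloxydiene partner (future C1) attacks the hydrogen-bearing bridgehead (C2), and the ester enolate released at C8 closes onto the vinyl terminus (C9). This strain-release (4+3) annulation gives bicyclo[4.1.1]octanone ester A2.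
- For: it is convergent, driven thermally by strain release, and forms the bridged four/seven-membered system more directly than any other plan. On convergency it is stronger than the chosen route.
- Against: the attacking carbon is tetrasubstituted and creates the C1 stereocentre intermolecularly with nothing to control its face. Seven-membered closure of an ester enolate onto an unactivated vinyl group must outrun protonation and smaller-ring pathways. A2 is far from the target: the C8 ester must become a methyl group, the C11 ketone must be reduced with the right sense, and the enone ring is still to be built from two side arms.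
- Comparison: the chosen route has the whole carbon skeleton, with the C8 methyl and the C4 oxygen in place, at its key step.

**Alternative 3:** The C5–C6 bond is cut and the enone ring is closed last. Forward, the silyl enol ether of an acetyl group on C3 adds 6-exo-dig to a gold-activated ethynyl group on C7 (for example with Ph3PAuNTf2), giving exo-methylene ketone A3, which then isomerises into conjugation.
- For: gold-catalysed Conia-ene closure of silyl enol ethers onto terminal alkynes is mild and dependable, the later alkene shift is downhill, and the enone appears only at the end. As a single step it is clearly more reliable than the photocyclisation.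
- Against: the substrate must already contain the cyclobutane with four contiguous stereocentres, the four-carbon bridge and both quaternary centres, with acetyl and ethynyl cis-1,3. The closure has to span the 1,3-positions of a cyclobutane and create the strain of the bicyclo[3.1.1]heptane.
- Comparison: the chosen plan spends its risky step on exactly the part that this alternative assumes.

Key step: step 10

## Remarks before the steps

- Skeleton numbering C1–C12 as defined above is used in the descriptive names of 12 and 15–20.
- The allylic carbinol centre made in step 3 (future C2) is carried as a mixture of epimers through 8–10 and removed in step 6.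
- The C4 configuration of 15–19 is removed in step 14.
- C2 of ester 5 is a mixture, because it is enolised in step 3.
- All selectivities stated are expectations.

## Route

**Step 1**
Reactants: 1 methyl 2-methyl-3-oxobutanoate; 2 3-chloro-2-methylprop-1-ene
Product: 4 methyl 2,6-dimethyl-3-oxohept-6-enoate, via sodium lithium dianion 3 (not isolated)
Conditions: NaH, THF, 0 °C; n-BuLi, 0 °C; then 2, 0 °C to rt; aq. NH4Cl
Reagents that add atoms: none
Why: Huckin–Weiler dianion alkylation: the more basic terminal carbanion of 3 is alkylated by the allylic chloride and the methyl-bearing alpha carbon is left alone. No lasting stereocentre is formed.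

**Step 2**
Reactants: 4 methyl 2,6-dimethyl-3-oxohept-6-enoate
Product: 5 methyl (3S)-3-hydroxy-2,6-dimethylhept-6-enoate (both C2 epimers)
Conditions: H2 (4 atm), RuCl2[(S)-binap] (0.5 mol%), MeOH, 50 °C
Reagents that add atoms: none
Why: Noyori hydrogenation of a β-keto ester: the chelated ketone is reduced under control of the (S)-BINAP ligand to the (3S)-carbinol whichever C2 epimer reacts. The isolated 1,1-disubstituted alkene is not expected to be reduced by this catalyst at low pressure.

**Step 3**
Reactants: 5 methyl (3S)-3-hydroxy-2,6-dimethylhept-6-enoate; 6 acrolein
Product: 8 methyl (2R,3S)-3-hydroxy-2-(1-hydroxyprop-2-en-1-yl)-2,6-dimethylhept-6-enoate (both epimers at the allylic carbinol), via dilithium dianion 7 (not isolated)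
Conditions: LiN(iPr)2 (2.2 equiv), THF, −78 to −20 °C; 6, −78 °C; AcOH quench at −78 °C
Reagents that add atoms: none
Why: Fráter–Seebach reaction of a β-hydroxy ester dianion, here as an aldol addition: in the lithium chelate the aldehyde attacks the enolate face away from the C4 chain, so the new C–C bond is anti to the alkoxide and the quaternary centre is (2R). Lithium ester enolates add 1,2 to acrolein at −78 °C. The new carbinol centre becomes a ketone in step 6.

**Step 4**
Reactants: 8 diol ester from step 3
Product: 9 methyl (1R,7S)-2,7-dihydroxy-1,4-dimethylcyclohept-3-ene-1-carboxylate (both C2 epimers)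
Conditions: second-generation Grubbs catalyst RuCl2(=CHPh)(PCy3)(H2IMes) (5 mol%), CH2Cl2 (5 mM), 40 °C
Reagents that add atoms: none
Why: Ring-closing metathesis between the vinyl carbinol and the 1,1-disubstituted alkene; the N-heterocyclic carbene catalyst is needed for the trisubstituted cycloheptene. Free allylic alcohols are tolerated and no stereocentre is touched.

**Step 5**
Reactants: 9 cycloheptene diol ester
Product: 10 (1S,2R)-2-(hydroxymethyl)-2,5-dimethylcyclohept-4-ene-1,3-diol (both C3 epimers)
Conditions: LiAlH4, THF, 0 °C to rt
Reagents that add atoms: none
Why: Hydride reduction of the neopentyl ester to the primary alcohol (future C12). The isolated alkene and the stereocentres are unaffected.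

**Step 6**
Reactants: 10 triol
Product: 11 (6S,7R)-6-hydroxy-7-(hydroxymethyl)-3,7-dimethylcyclohept-2-en-1-one
Conditions: MnO2 (activated, excess), CH2Cl2, rt
Reagents that add atoms: none
Why: MnO2 oxidises only the allylic secondary alcohol, so both carbinol epimers converge on one enone and the saturated primary and secondary alcohols remain. Neutral conditions avoid retro-aldol loss of the β-hydroxy groups.

**Step 7**
Reactants: 11 enone diol
Product: 12 cyclic di-tert-butylsilylene of 11 (O11 and O12 joined through Si(t-Bu)2; six-membered silylene ring trans-fused to the cycloheptenone)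
Conditions: t-Bu2Si(OTf)2, 2,6-lutidine, CH2Cl2, 0 °C
Reagents that add atoms: di-tert-butylsilyl bis(trifluoromethanesulfonate), CC(C)(C)[Si](OS(=O)(=O)C(F)(F)F)(OS(=O)(=O)C(F)(F)F)C(C)(C)C
Why: 1,3-Diol protection as a six-membered silylene. The trans ring fusion places O11 and C12 equatorial and forces the C1 methyl pseudoaxial on one face of the enone, which is the control element for step 9; the silylene also withstands Lewis acid.

**Step 8**
Reactants: 13 3-methylbut-2-enal
Product: 14 (E)-tert-butyl(dimethyl)[(3-methylbuta-1,3-dien-1-yl)oxy]silane
Conditions: TBSOTf, Et3N, Et2O, 0 °C to rt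
Reagents that add atoms: tert-butyldimethylsilyl trifluoromethanesulfonate, CC(C)(C)[Si](C)(C)OS(=O)(=O)C(F)(F)F
Why: Soft enolisation: O-silylation of the enal followed by gamma-deprotonation by the amine gives the cross-conjugated silyl dienol ether, with E geometry at the enol ether. The tert-butyldimethylsilyl ether is chosen over trimethylsilyl for stability towards the Lewis acid of step 9 and chromatography.

**Step 9**
Reactants: 12 silylene-protected enone; 14 silyl dienol ether
Product: 15 cis-fused Diels–Alder adduct, the precursor of the key step (bicyclo[5.4.0]undec-5-en-2-one numbered C1–C11 as in the target: C2 ketone, C5=C6 with CH3 on C6, H3 and CH3-8 cis, cyclohexene ring on the C12 face of the seven-membered ring, TBSO-4 cis to the C3–C2 bond, O11/O12 silylene)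
Conditions: AlBr3/AlMe3 (10:1, 0.3 equiv), PhMe/CH2Cl2, −10 °C
Reagents that add atoms: none
Why: Lewis-acid-promoted Diels–Alder reaction of a silyloxydiene with a β,β-disubstituted enone. The unsubstituted CH2 terminus of 14, whose nucleophilicity is reinforced by the 1-silyloxy and 3-methyl groups, bonds to C8, and the oxygen-bearing terminus bonds to C3. Suprafacial addition anti to the pseudoaxial C1 methyl sets the cis fusion and C8; endo orientation puts the silyloxy group cis to C2.

**Step 10**
Reactants: 15 cis-fused cycloheptanone
Product: 16 tricyclic cyclobutanol (as 15 with a C2–C7 bond; tertiary OH on C2 on the side of the C4–C6 bridge; H7 on the side of the C9–C11 bridge)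
Conditions: hv (300 nm, Pyrex), degassed C6H6 (0.01 M), 5–10 °C
Reagents that add atoms: none
Why: Norrish–Yang photocyclisation, the known reaction of excited alkanones that carry a gamma C–H bond: n→π* excitation of the C2 ketone, the only chromophore absorbing near 300 nm, is followed by transfer of the pseudoaxial allylic hydrogen on C7 to the carbonyl oxygen through the six-membered array O=C2–C3–C8–C7–H, and the ketyl/allyl 1,4-biradical recombines at C2–C7. The ring closed is the four-membered ring C2–C3–C8–C7, by radical–radical coupling across the 1,4-biradical; this turns the cyclohexene into the bicyclo[3.1.1]heptene and the cycloheptane into the bridged bicyclo[4.1.1]octane. The new stereocentres C2 and C7 are set by the ring system alone: C2 is held on C3 and can only reach the face of C7 cis to the C3–C2 bond, so the hydroxyl ends on the side of the C4–C6 bridge and H7 on the side of the C9–C11 bridge, and no other diastereomer of this cage can exist. Abstraction must occur at C7 and not at C9, C10 or the C8 methyl: C7–H is the only allylic gamma C–H bond, and the endo C4 silyloxy group destabilises the half-chair with C9 axial (syn-diaxial O4/C9), which favours the conformer with C2 axial and syn to the pseudoaxial H7. Closure must occur at C7 and not at the other allyl terminus C5: in the reactive conformer the ring torsion of the cycloheptanone aims the C2 p-orbital at C7, while C5 lies off that axis and is flanked by the silyloxy-bearing C4. Cyclisation must beat Norrish type 2 cleavage of C3–C8: that bond lies close to the plane of the cyclohexenyl radical and overlaps poorly with both radical orbitals. Alpha-cleavage at the quaternary C1 is the main uncertainty; low temperature and low conversion are used against it.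

**Step 11**
Reactants: 16 tricyclic cyclobutanol
Product: 17 methyl oxalate of 16 (C2–O–CO–CO2Me)
Conditions: ClC(O)CO2Me, DMAP, Et3N, CH2Cl2, 0 °C to rt
Reagents that add atoms: methyl chlorooxoacetate, COC(=O)C(Cl)=O
Why: DMAP-catalysed acylation with a small, very reactive acid chloride. No alkoxide is formed, so the 2-vinylcyclobutanol cannot fragment, and elimination is impossible because every β-hydrogen is at a bridgehead.

**Step 12**
Reactants: 17 methyl oxalate
Product: 18 deoxygenated tricycle (as 16 with H in place of OH on C2, same face)
Conditions: Bu3SnH (slow addition), AIBN, PhMe, 110 °C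
Reagents that add atoms: none
Why: Radical deoxygenation of a tertiary alcohol through its methyl oxalate (Dolan–MacMillan variant of the Barton–McCombie reaction). The C2 radical is bonded to three ring atoms, so hydrogen can only be delivered to the position the oxygen occupied and the configuration is retained. Ring opening of the cyclobutyl radical is slow because the ring bonds lie near the nodal plane of the singly occupied orbital.

**Step 13**
Reactants: 18 deoxygenated tricycle
Product: 19 triol (C4–OH allylic, C11–OH, C12–OH)
Conditions: HF·pyridine, THF/pyridine, 0 °C to rt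
Reagents that add atoms: none
Why: Fluoride cleaves the silylene and the silyl ether in one operation. The substrate has no other acid- or base-labile group at this stage.

**Step 14**
Reactants: 19 triol
Product: 20 enone diol (C4 ketone, C5=C6 enone, C11–OH, C12–OH)
Conditions: MnO2 (activated, excess), CH2Cl2, rt
Reagents that add atoms: none
Why: Chemoselective allylic oxidation, as in the verbenol-to-verbenone oxidation; the saturated primary and secondary alcohols are not oxidised. C2 no longer carries oxygen, so the new ketone cannot trigger retro-aldol opening of the cyclobutane.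

**Step 15**
Reactants: 20 enone diol; 21 angelic acid
Product: 23 target bis-angelate CNP0240716.1, via mixed anhydride 22 (not isolated)
Conditions: 21 (6 equiv), 2,4,6-Cl3C6H2COCl, Et3N, PhMe, rt; then 20, 80 °C
Reagents that add atoms: none
Why: Yamaguchi esterification: the alcohols attack the angeloyl carbonyl of 22 because the aryl carbonyl is shielded by its two ortho chlorines. No nucleophilic catalyst is used, since addition–elimination of such catalysts at the β-carbon is what isomerises angelates to tiglates.

## Compound list

1 | methyl 2-methyl-3-oxobutanoate | CC(=O)C(C)C(=O)OC | starting material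
2 | 3-chloro-2-methylprop-1-ene | C=C(C)CCl | starting material
3 | sodium lithium dianion of 1 | [Na+].[Li+].C=C([O-])C(C)=C([O-])OC | intermediate
4 | methyl 2,6-dimethyl-3-oxohept-6-enoate | COC(=O)C(C)C(=O)CCC(C)=C | intermediate
5 | methyl (3S)-3-hydroxy-2,6-dimethylhept-6-enoate (both C2 epimers) | COC(=O)C(C)[C@@H](O)CCC(C)=C | intermediate
6 | acrolein (prop-2-enal) | C=CC=O | starting material
7 | dilithium dianion of 5 | [Li+].[Li+].COC([O-])=C(C)[C@@H]([O-])CCC(C)=C | intermediate
8 | methyl (2R,3S)-3-hydroxy-2-(1-hydroxyprop-2-en-1-yl)-2,6-dimethylhept-6-enoate (both allylic carbinol epimers) | COC(=O)[C@@](C)(C(O)C=C)[C@@H](O)CCC(C)=C | intermediate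
9 | methyl (1R,7S)-2,7-dihydroxy-1,4-dimethylcyclohept-3-ene-1-carboxylate (both C2 epimers) | COC(=O)[C@@]1(C)C(O)C=C(C)CC[C@@H]1O | intermediate
10 | (1S,2R)-2-(hydroxymethyl)-2,5-dimethylcyclohept-4-ene-1,3-diol (both C3 epimers) | OC[C@@]1(C)C(O)C=C(C)CC[C@@H]1O | intermediate
11 | (6S,7R)-6-hydroxy-7-(hydroxymethyl)-3,7-dimethylcyclohept-2-en-1-one | OC[C@@]1(C)C(=O)C=C(C)CC[C@@H]1O | intermediate
12 | cyclic di-tert-butylsilylene of 11 (trans-fused 1,3-dioxa-2-silinane) | CC(C)(C)[Si]1(OC[C@@]2(C)C(=O)C=C(C)CC[C@@H]2O1)C(C)(C)C | intermediate
13 | 3-methylbut-2-enal | CC(C)=CC=O | starting material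
14 | (E)-tert-butyl(dimethyl)[(3-methylbuta-1,3-dien-1-yl)oxy]silane | C=C(C)/C=C/O[Si](C)(C)C(C)(C)C | intermediate
15 | cis-fused Diels–Alder adduct (C2 ketone; H3/CH3-8 cis; TBSO-4 cis to C2; O11/O12 silylene) | CC(C)(C)[Si]1(OC[C@@]2(C)C(=O)[C@H]3[C@@H](O[Si](C)(C)C(C)(C)C)C=C(C)C[C@@]3(C)CC[C@@H]2O1)C(C)(C)C | intermediate
16 | tricyclic cyclobutanol (C2–C7 bond; C2–OH on the side of the C4–C6 bridge) | CC(C)(C)[Si]1(OC[C@@]2(C)[C@]3(O)[C@H]4[C@@H](O[Si](C)(C)C(C)(C)C)C=C(C)[C@@H]3[C@@]4(C)CC[C@@H]2O1)C(C)(C)C | intermediate
17 | methyl oxalate of 16 | CC(C)(C)[Si]1(OC[C@@]2(C)[C@]3(OC(=O)C(=O)OC)[C@H]4[C@@H](O[Si](C)(C)C(C)(C)C)C=C(C)[C@@H]3[C@@]4(C)CC[C@@H]2O1)C(C)(C)C | intermediate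
18 | deoxygenated tricycle (C2–H; C4–OTBS; O11/O12 silylene) | CC(C)(C)[Si]1(OC[C@@]2(C)[C@@H]3[C@H]4[C@@H](O[Si](C)(C)C(C)(C)C)C=C(C)[C@@H]3[C@@]4(C)CC[C@@H]2O1)C(C)(C)C | intermediate
19 | tricyclic triol (C4–OH, C11–OH, C12–OH) | OC[C@@]1(C)[C@@H]2[C@H]3[C@@H](O)C=C(C)[C@@H]2[C@@]3(C)CC[C@@H]1O | intermediate
20 | tricyclic enone diol (C4 ketone, C11–OH, C12–OH) | OC[C@@]1(C)[C@@H]2[C@H]3C(=O)C=C(C)[C@@H]2[C@@]3(C)CC[C@@H]1O | intermediate
21 | angelic acid, (Z)-2-methylbut-2-enoic acid | C/C=C(/C)C(=O)O | starting material
22 | angelic 2,4,6-trichlorobenzoic mixed anhydride | C/C=C(/C)C(=O)OC(=O)c1c(Cl)cc(Cl)cc1Cl | intermediate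
23 | CNP0240716.1, the 11,12-bis-angelate of 20 | C/C=C(/C)C(=O)OC[C@@]1(C)[C@@H]2[C@H]3C(=O)C=C(C)[C@@H]2[C@@]3(C)CC[C@@H]1OC(=O)/C(C)=C\C | target

## Step count and least certain steps

Total step count: 15. Longest linear sequence: 14 steps (steps 1–7 and 9–15); step 8 prepares the diene in parallel.

**Step 10 (key step).** The most likely failure is Norrish type 1 alpha-cleavage of the C1–C2 bond, favoured by the quaternary C1, outrunning gamma-hydrogen abstraction. This would open the ring or epimerise C1 on recombination. Also possible are charge-transfer quenching or oxetane formation with the C5=C6 alkene, closure of the biradical at C5, and type 2 cleavage of C3–C8. The fallback sets out from 15 and returns at 18, reaching the same C2/C7 biradical thermally and without an excited ketone.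
- 15 is converted into its oxime F1 (NH2OH·HCl, pyridine, EtOH, 80 °C) and then the O-pivaloyl oxime F2 (pivaloyl chloride, Et3N).
- Heating F2 with catalytic Cu(MeCN)4PF6 and 2,2'-bipyridine cleaves the N–O bond to an iminyl radical on C2. This abstracts the same allylic hydrogen from C7 through the same six-membered array. The allyl radical is oxidised by the divalent copper formed and captured by nitrogen at C7, which is favoured over C5 because C5 adjoins the electron-withdrawing silyloxy carbon. The product is the bridged 1-pyrroline F3 (a Hofmann–Löffler–Freytag-type amination).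
- NaBH4 in MeOH reduces the C2=N bond to the bridged pyrrolidine F4; the rings dictate the C2 configuration.
- Nitrogen deletion of F4 with N-(benzyloxy)-N-(pivaloyloxy)-4-(trifluoromethyl)benzamide (THF, 45 °C) goes through the isodiazene, loses N2, and the 1,4-biradical collapses to the cyclobutane 18. Steps 11 and 12 are then not needed.

**Step 9.** Likely failures are slow cycloaddition at the β,β-disubstituted enone with Lewis-acid destruction of the dienol ether, loss of silanol from the β-silyloxy ketone product, and erosion of endo or facial selectivity. The fallback sets out from 12 and returns at 20, using a robust hydrocarbon diene and adding the C4 oxygen afterwards.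
- 12 and isoprene with catalytic AlCl3 in toluene (rt to 40 °C) give the cis-fused adduct F5 with the same regiochemistry and facial sense.
- Irradiation as in step 10 gives cyclobutanol F6.
- Acylation as in step 11 gives oxalate F7, and Bu3SnH/AIBN gives the pinene-like alkene F8.
- Allylic C–H oxidation at C4 with CrO3·3,5-dimethylpyrazole (CH2Cl2, −20 °C), the α-pinene-to-verbenone transformation, gives enone F9.
- HF·pyridine then gives 20.
- This series lacks the conformational bias that the C4 silyloxy group provides in step 10.

**Step 12 (with step 11).** Likely failures are incomplete acylation of the hindered tertiary cyclobutanol, reduction of the intermediate alkoxycarbonyl radical to a formate before it loses CO2, and strain-driven opening of the cyclobutyl radical. The fallback sets out from 16 and returns at 18 (Barton–Crich deoxygenation, no tin radical, faster hydrogen donor).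
- 16 with excess oxalyl chloride in benzene gives the chlorooxalate F10.
- F10 with the sodium salt of N-hydroxypyridine-2-thione and catalytic DMAP gives the mixed oxalate thiohydroxamate F11.
- Photolysis of F11 with a tungsten lamp in benzene containing t-BuSH loses two CO2, and the thiol traps the C2 radical to give 18.

**Step 3.** Likely failures are low conversion of the tetrasubstituted dianion, retro-aldol reversal, and conjugate addition or polymerisation of acrolein. The fallback sets out from 5 and returns at 8, using a cyclic mono-enolate in place of the dianion.
- LiOH hydrolysis of 5 gives acid F12.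
- Acetalisation with pivalaldehyde (PPTS, azeotropic removal of water) gives the cis-2-tert-butyl-1,3-dioxan-4-one F13.
- Deprotonation with LiN(iPr)2 at −78 °C and addition of acrolein gives F14; the electrophile enters trans to the C6 side chain, the same sense as in step 3.
- NaOMe in MeOH opens F14 to 8.

**Step 15.** Likely failures are incomplete acylation of the hindered C11 hydroxyl and Z to E isomerisation of the angelate on prolonged heating. The fallback sets out from 20 and returns at 23, building the Z-alkenes after acylation.
- Both hydroxyls are acylated with 2-(diphenoxyphosphoryl)propanoic acid (DCC, DMAP, CH2Cl2) to give bis-phosphonate F15.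
- Double Ando-type Horner–Wadsworth–Emmons olefination (NaH, THF, −78 °C, then acetaldehyde) gives the two (Z)-2-methylbut-2-enoates of 23.

## Further compounds

F1 | step 10 | oxime of 15 | CC(C)(C)[Si]1(OC[C@@]2(C)C(=NO)[C@H]3[C@@H](O[Si](C)(C)C(C)(C)C)C=C(C)C[C@@]3(C)CC[C@@H]2O1)C(C)(C)C
F2 | step 10 | O-pivaloyl oxime of 15 | CC(C)(C)[Si]1(OC[C@@]2(C)C(=NOC(=O)C(C)(C)C)[C@H]3[C@@H](O[Si](C)(C)C(C)(C)C)C=C(C)C[C@@]3(C)CC[C@@H]2O1)C(C)(C)C
F3 | step 10 | bridged 1-pyrroline (C2=N, N–C7) | CC(C)(C)[Si]1(OC[C@@]2(C)C3=N[C@@H]5C(C)=C[C@H](O[Si](C)(C)C(C)(C)C)[C@H]3[C@]5(C)CC[C@@H]2O1)C(C)(C)C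
F4 | step 10 | bridged pyrrolidine (C2–NH–C7) | CC(C)(C)[Si]1(OC[C@@]2(C)[C@H]3N[C@@H]5C(C)=C[C@H](O[Si](C)(C)C(C)(C)C)[C@H]3[C@]5(C)CC[C@@H]2O1)C(C)(C)C
F5 | step 9 | isoprene adduct of 12 (cis-fused, C4 methylene) | CC(C)(C)[Si]1(OC[C@@]2(C)C(=O)[C@H]3CC=C(C)C[C@@]3(C)CC[C@@H]2O1)C(C)(C)C
F6 | step 9 | cyclobutanol from F5 | CC(C)(C)[Si]1(OC[C@@]2(C)[C@]3(O)[C@H]4CC=C(C)[C@@H]3[C@@]4(C)CC[C@@H]2O1)C(C)(C)C
F7 | step 9 | methyl oxalate of F6 | CC(C)(C)[Si]1(OC[C@@]2(C)[C@]3(OC(=O)C(=O)OC)[C@H]4CC=C(C)[C@@H]3[C@@]4(C)CC[C@@H]2O1)C(C)(C)C
F8 | step 9 | deoxygenated alkene from F7 | CC(C)(C)[Si]1(OC[C@@]2(C)[C@@H]3[C@H]4CC=C(C)[C@@H]3[C@@]4(C)CC[C@@H]2O1)C(C)(C)C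
F9 | step 9 | silylene-protected enone (C4 ketone) | CC(C)(C)[Si]1(OC[C@@]2(C)[C@@H]3[C@H]4C(=O)C=C(C)[C@@H]3[C@@]4(C)CC[C@@H]2O1)C(C)(C)C
F10 | step 12 | chlorooxalate of 16 | CC(C)(C)[Si]1(OC[C@@]2(C)[C@]3(OC(=O)C(Cl)=O)[C@H]4[C@@H](O[Si](C)(C)C(C)(C)C)C=C(C)[C@@H]3[C@@]4(C)CC[C@@H]2O1)C(C)(C)C
F11 | step 12 | mixed oxalate of 16 with N-hydroxypyridine-2-thione | CC(C)(C)[Si]1(OC[C@@]2(C)[C@]3(OC(=O)C(=O)ON5C=CC=CC5=S)[C@H]4[C@@H](O[Si](C)(C)C(C)(C)C)C=C(C)[C@@H]3[C@@]4(C)CC[C@@H]2O1)C(C)(C)C
F12 | step 3 | (3S)-3-hydroxy-2,6-dimethylhept-6-enoic acid | OC(=O)C(C)[C@@H](O)CCC(C)=C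
F13 | step 3 | cis-2-tert-butyl-5-methyl-6-(3-methylbut-3-enyl)-1,3-dioxan-4-one | CC(C)(C)[C@@H]1OC(=O)C(C)[C@H](CCC(C)=C)O1
F14 | step 3 | aldol adduct of F13 with acrolein (new bond trans to the C6 chain) | CC(C)(C)[C@@H]1OC(=O)[C@@](C)(C(O)C=C)[C@H](CCC(C)=C)O1
F15 | step 15 | bis[2-(diphenoxyphosphoryl)propanoate] of 20 | CC(C(=O)OC[C@@]1(C)[C@@H]2[C@H]3C(=O)C=C(C)[C@@H]2[C@@]3(C)CC[C@@H]1OC(=O)C(C)P(=O)(Oc4ccccc4)Oc5ccccc5)P(=O)(Oc6ccccc6)Oc7ccccc7
A1 | alternative 1 | tricyclic hydroxy ester | COC(=O)[C@@]1(C)[C@@H]2[C@H]3C(=O)C=C(C)[C@@H]2[C@@]3(C)CC[C@@H]1O
A2 | alternative 2 | bicyclo[4.1.1]octanone ester | CC(C)(C)[Si](C)(C)OC[C@@]1(C)[C@@H]2[C@@H](CO[Si](C)(C)C(C)(C)C)[C@@](C(=O)OC)([C@H]2C3(C)OCCO3)CCC1=O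
A3 | alternative 3 | tricyclic exo-methylene ketone | CC(C)(C)[Si](C)(C)OC[C@@]1(C)[C@@H]2[C@H]3C(=O)CC(=C)[C@@H]2[C@@]3(C)CC[C@@H]1O[Si](C)(C)C(C)(C)C
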